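**Retrosynthetic overview**
- ε,ε-Carotene ⇒ cut both C12–C13 and C12'–C13' sp2–sp2 single bonds at once: two copies of a C16 dienyne (ε ring + C7–C12, terminal alkyne C11≡C12) and one C8 unit, (2E,4E,6E)-2,7-diiodoocta-2,4,6-triene (C13–C13' with both C20 methyls).
- Enabling feature: the C2 axis through the midpoint of C15=C15' makes the two bonds equivalent. C13/C13' are methyl-bearing alkene carbons (an α-methylvinyl iodide of fixed geometry), and C11=C12/C11'=C12' are 1,2-disubstituted E-alkenes (a syn-hydrometalated terminal alkyne).
- C16 dienyne ⇒ (S)-α-ionone by Horner–Wadsworth–Emmons olefination (C9=C10), ester-to-aldehyde redox and one-carbon alkyne homologation. (S)-α-Ionone ⇒ racemic α-ionone by lipase resolution of one racemic α-ionol diastereomer, which fixes C6.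
- C8 diiodide ⇒ (E)-oct-4-ene-2,6-diyne (double hydrozirconation–iodination) ⇒ (E)-1,2-dichloroethene + two propyne.
- Rings: none is formed; both ε rings (C1–C6 with their three methyls) are carried intact from α-ionone.

Key step: step 12

Assumption: commercial α-ionone is the racemate, and the racemic α-ionol 4-nitrobenzoate that crystallises is taken to be the (6R*,9R*) pair, so that the enantiomer left unacylated by the lipase carries 6S.

**Step 1**
Reactants: 1 (±)-α-ionone, (3E)-4-(2,6,6-trimethylcyclohex-2-en-1-yl)but-3-en-2-one (racemic)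
Product: 2 (±)-α-ionol, (3E)-4-(2,6,6-trimethylcyclohex-2-en-1-yl)but-3-en-2-ol (both racemic diastereomers)
Conditions: NaBH4, CeCl3·7H2O, MeOH, 0 °C
Reagents that add atoms: none
Why: Luche reduction should give clean 1,2-reduction of the enone; the carbinol centre C9 forms without control (sorted out in steps 2–4) and C6 is untouched.

**Step 2**
Reactants: 2 (±)-α-ionol (diastereomer mixture)
Product: 3 rac-(2S*,3E)-4-[(1S*)-2,6,6-trimethylcyclohex-2-en-1-yl]but-3-en-2-yl 4-nitrobenzoate (the (6R*,9R*) pair, racemic)
Conditions: 4-O2NC6H4COCl, pyridine, DMAP (cat.), CH2Cl2, 0 °C → rt; fractional crystallisation from hexane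
Reagents that add atoms: 4-nitrobenzoyl chloride, O=C(Cl)c1ccc(cc1)[N+](=O)[O-]
Why: Esterification with an acyl chloride gives crystalline derivatives; the two racemic diastereomers are different compounds, so repeated crystallisation should leave one racemic pair, and no stereocentre is created.

**Step 3**
Reactants: 3 rac-(6R*,9R*)-α-ionyl 4-nitrobenzoate
Product: 4 rac-(2S*,3E)-4-[(1S*)-2,6,6-trimethylcyclohex-2-en-1-yl]but-3-en-2-ol (rac-(6R*,9R*)-α-ionol)
Conditions: K2CO3 (0.2 equiv), MeOH, rt
Reagents that add atoms: none
Why: Base-catalysed transesterification (methanolysis) of the activated aryl ester should free the allylic alcohol without touching either stereocentre.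

**Step 4**
Reactants: 4 rac-(6R*,9R*)-α-ionol
Product: 5 (2S,3E)-4-[(1S)-2,6,6-trimethylcyclohex-2-en-1-yl]but-3-en-2-ol ((6S,9S)-α-ionol, the unreacted enantiomer)
Conditions: Burkholderia cepacia lipase, vinyl acetate, t-BuOMe, rt, stopped just beyond half conversion; chromatography
Reagents that add atoms: none
Why: Lipase-catalysed kinetic resolution by irreversible transesterification: secondary alcohols with one small (methyl) and one large (alkenyl) group are acylated at the R carbinol centre, so the (6R,9R) enantiomer is esterified and (6S,9S) stays behind; because 4 is a single racemic diastereomer, this choice at C9 fixes the absolute configuration at C6.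

**Step 5**
Reactants: 5 (6S,9S)-α-ionol
Product: 6 (S)-α-ionone, (3E)-4-[(1S)-2,6,6-trimethylcyclohex-2-en-1-yl]but-3-en-2-one
Conditions: MnO2 (activated, excess), CH2Cl2, rt
Reagents that add atoms: none
Why: MnO2 oxidation of the allylic alcohol under neutral conditions should delete the auxiliary carbinol centre and leave the doubly allylic C6–H stereocentre intact.

**Step 6**
Reactants: 6 (S)-α-ionone
Product: 7 ethyl (2E,4E)-3-methyl-5-[(1S)-2,6,6-trimethylcyclohex-2-en-1-yl]penta-2,4-dienoate
Conditions: (EtO)2P(O)CH2CO2Et, NaH (slightly less than the phosphonate), THF, 0 °C → rt; chromatography to remove the 2Z isomer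
Reagents that add atoms: triethyl phosphonoacetate, CCOC(=O)CP(=O)(OCC)OCC
Why: Horner–Wadsworth–Emmons olefination of the methyl ketone should give mainly the E trisubstituted alkene (C9=C10); the stabilised phosphonate anion, used without excess NaH, is too weak a base to deprotonate C6, so the stereocentre should survive.

**Step 7**
Reactants: 7 ethyl ester
Product: 8 (2E,4E)-3-methyl-5-[(1S)-2,6,6-trimethylcyclohex-2-en-1-yl]penta-2,4-dien-1-ol
Conditions: i-Bu2AlH (2.2 equiv), CH2Cl2, −78 °C; aqueous potassium sodium tartrate work-up
Reagents that add atoms: none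
Why: Hydride reduction of the conjugated ester with diisobutylaluminium hydride should stop cleanly at the allylic alcohol by 1,2-addition without touching the diene geometry.

**Step 8**
Reactants: 8 dienol
Product: 9 (2E,4E)-3-methyl-5-[(1S)-2,6,6-trimethylcyclohex-2-en-1-yl]penta-2,4-dienal
Conditions: MnO2 (activated, excess), CH2Cl2, rt, dark
Reagents that add atoms: none
Why: Selective MnO2 oxidation of the primary allylic alcohol should give the dienal under neutral conditions that do not scramble C9=C10 or C6.

**Step 9**
Reactants: 9 dienal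
Product: 10 (6S)-1,5,5-trimethyl-6-[(1E,3E)-3-methylhexa-1,3-dien-5-yn-1-yl]cyclohex-1-ene
Conditions: Me3SiCHN2, LiN(i-Pr)2, THF, −78 °C; then 9, −78 °C → rt
Reagents that add atoms: trimethylsilyldiazomethane, C[Si](C)(C)C=[N+]=[N-]
Why: Colvin rearrangement: addition of the lithiated silyldiazomethane to the aldehyde, Peterson-type loss of silanolate, loss of N2 and 1,2-hydrogen shift of the alkylidene carbene should give the terminal alkyne in one step, without the alcohol-addition side reactions that enals show under basic methanolic homologation.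

**Step 10**
Reactants: 11 (E)-1,2-dichloroethene; 12 propyne (3 equiv)
Product: 13 (4E)-oct-4-ene-2,6-diyne
Conditions: Pd(PPh3)4 (5 mol %), CuI (10 mol %), piperidine, THF, rt; product handled in solution because of its volatility
Reagents that add atoms: none
Why: Twofold Sonogashira coupling of the vinylic dichloride proceeds with retention, so the E geometry of the future C15=C15' bond is taken over from the starting material.

**Step 11**
Reactants: 13 (4E)-oct-4-ene-2,6-diyne
Product: 15 (2E,4E,6E)-2,7-diiodoocta-2,4,6-triene, via bis(alkenylzirconocene chloride) 14 (not isolated)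
Conditions: Cp2Zr(H)Cl (2.4 equiv), THF, 50 °C, dark; then I2 (2.1 equiv), THF, −78 → 0 °C
Reagents that add atoms: iodine, II
Why: Syn-hydrozirconation of both methyl-capped alkynes, equilibrated by the slight excess of Cp2Zr(H)Cl to the regioisomer with zirconium on the less hindered methyl-bearing carbons (C13/C13'), followed by iodinolysis of the C–Zr bonds with retention, should place each iodine trans to the chain.

**Step 12**
Reactants: 10 C16 dienyne (2.3 equiv); 15 (2E,4E,6E)-2,7-diiodoocta-2,4,6-triene (1.0 equiv)
Product: 19 (6S,6'S)-ε,ε-carotene, via alkenylzirconocene chloride 16 (not isolated), via alkenylzinc chloride 17 (not isolated), via monocoupled C24 alkenyl iodide 18 (not isolated)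
Conditions: 10, Cp2Zr(H)Cl (2.4 equiv), THF, rt, dark; then ZnCl2 (2.4 equiv), 15, Pd(PPh3)4 (5 mol %), THF, 0 °C → rt, dark, argon
Reagents that add atoms: none
Why: Syn-hydrozirconation of the terminal alkyne of 10 puts zirconium on C12 and gives the 11E alkenylzirconocene 16, which ZnCl2 converts into alkenylzinc 17; zerovalent palladium inserts into a C13–I bond of 15, and transmetalation and reductive elimination form C12–C13 with retention at both alkenes, after which the monocoupled iodide 18 re-enters the same cycle and the second C16 unit is joined to this C24 fragment at C12'–C13'. The closest known reaction type is the Negishi alkenyl–alkenyl coupling of hydrozirconated enynes with alkenyl iodides in the presence of ZnCl2, a standard way to all-E polyenes. No ring is closed and no stereocentre is created: the 11E/11'E geometries come from syn addition of Zr–H, the 13E/13'E geometries are carried over from 15 by the stereoretentive coupling, and C6/C6' are spectators under these neutral conditions. The step needs chemoselective hydrometalation of the alkyne beside the C7=C8–C9=C10 diene and the ring alkene, which the much higher rate of Cp2Zr(H)Cl with a terminal alkyne and the use of one equivalent per alkyne should secure, and it needs complete twofold coupling, which the excess of 17 and the symmetry-equivalent, unhindered-partner C–I bonds should secure. In one operation two C–C bonds, two E-alkenes and the whole C40 nonaene are made from a C16 enyne and a C8 triene.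

**Compound list**
1 | (±)-α-ionone, (3E)-4-(2,6,6-trimethylcyclohex-2-en-1-yl)but-3-en-2-one, racemic | CC1=CCCC(C)(C)C1/C=C/C(C)=O | starting material
2 | (±)-α-ionol, (3E)-4-(2,6,6-trimethylcyclohex-2-en-1-yl)but-3-en-2-ol, both racemic diastereomers | CC1=CCCC(C)(C)C1/C=C/C(C)O | intermediate
3 | rac-(2S*,3E)-4-[(1S*)-2,6,6-trimethylcyclohex-2-en-1-yl]but-3-en-2-yl 4-nitrobenzoate, (6R*,9R*) pair, racemate (one enantiomer drawn) | CC1=CCCC(C)(C)[C@@H]1/C=C/[C@H](C)OC(=O)c1ccc(cc1)[N+](=O)[O-] | intermediate
4 | rac-(2S*,3E)-4-[(1S*)-2,6,6-trimethylcyclohex-2-en-1-yl]but-3-en-2-ol, rac-(6R*,9R*)-α-ionol (one enantiomer drawn) | CC1=CCCC(C)(C)[C@@H]1/C=C/[C@H](C)O | intermediate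
5 | (2S,3E)-4-[(1S)-2,6,6-trimethylcyclohex-2-en-1-yl]but-3-en-2-ol, (6S,9S)-α-ionol | CC1=CCCC(C)(C)[C@@H]1/C=C/[C@H](C)O | intermediate
6 | (S)-α-ionone, (3E)-4-[(1S)-2,6,6-trimethylcyclohex-2-en-1-yl]but-3-en-2-one | CC1=CCCC(C)(C)[C@@H]1/C=C/C(C)=O | intermediate
7 | ethyl (2E,4E)-3-methyl-5-[(1S)-2,6,6-trimethylcyclohex-2-en-1-yl]penta-2,4-dienoate | CC1=CCCC(C)(C)[C@@H]1/C=C/C(C)=C/C(=O)OCC | intermediate
8 | (2E,4E)-3-methyl-5-[(1S)-2,6,6-trimethylcyclohex-2-en-1-yl]penta-2,4-dien-1-ol | CC1=CCCC(C)(C)[C@@H]1/C=C/C(C)=C/CO | intermediate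
9 | (2E,4E)-3-methyl-5-[(1S)-2,6,6-trimethylcyclohex-2-en-1-yl]penta-2,4-dienal | CC1=CCCC(C)(C)[C@@H]1/C=C/C(C)=C/C=O | intermediate
10 | (6S)-1,5,5-trimethyl-6-[(1E,3E)-3-methylhexa-1,3-dien-5-yn-1-yl]cyclohex-1-ene | CC1=CCCC(C)(C)[C@@H]1/C=C/C(C)=C/C#C | intermediate
11 | (E)-1,2-dichloroethene | Cl/C=C/Cl | starting material
12 | propyne | CC#C | starting material
13 | (4E)-oct-4-ene-2,6-diyne | CC#C/C=C/C#CC | intermediate
14 | [(2E,4E,6E)-octa-2,4,6-triene-2,7-diyl]bis[chlorobis(cyclopentadienyl)zirconium], each zirconium trans to the chain | Cl[Zr](C1C=CC=C1)(C1C=CC=C1)/C(C)=C/C=C/C=C(C)/[Zr](Cl)(C1C=CC=C1)C1C=CC=C1 | intermediate (not isolated)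
15 | (2E,4E,6E)-2,7-diiodoocta-2,4,6-triene, each iodine trans to the chain | I/C(C)=C/C=C/C=C(C)/I | intermediate
16 | chlorobis(cyclopentadienyl)[(1E,3E,5E)-4-methyl-6-[(1S)-2,6,6-trimethylcyclohex-2-en-1-yl]hexa-1,3,5-trien-1-yl]zirconium | CC1=CCCC(C)(C)[C@@H]1/C=C/C(C)=C/C=C/[Zr](Cl)(C1C=CC=C1)C1C=CC=C1 | intermediate (not isolated)
17 | chloro[(1E,3E,5E)-4-methyl-6-[(1S)-2,6,6-trimethylcyclohex-2-en-1-yl]hexa-1,3,5-trien-1-yl]zinc | CC1=CCCC(C)(C)[C@@H]1/C=C/C(C)=C/C=C/[Zn]Cl | intermediate (not isolated)
18 | (6S)-6-[(1E,3E,5E,7E,9E,11E)-12-iodo-3,7-dimethyltrideca-1,3,5,7,9,11-hexaen-1-yl]-1,5,5-trimethylcyclohex-1-ene | CC1=CCCC(C)(C)[C@@H]1/C=C/C(C)=C/C=C/C(C)=C/C=C/C=C(C)/I | intermediate (not isolated)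
19 | (6S,6'S)-ε,ε-carotene, all-E | CC1=CCCC(C)(C)[C@@H]1/C=C/C(C)=C/C=C/C(C)=C/C=C/C=C(C)/C=C/C=C(C)/C=C/[C@@H]1C(C)=CCCC1(C)C | target

**Step count and risks**
Total step count: 12. Longest linear sequence: 10 steps (steps 1–9, then step 12); steps 10–11 form the short second branch.

Steps most likely to fail:

1. Step 12. The twofold coupling may stall at the monocoupled stage, the alkenylzinc may homocouple, and the growing polyene may lose E/Z purity under light or palladium; all of these give hydrocarbon mixtures that are hard to separate. Fallback: setting out from 10, Cp2Zr(H)Cl-catalysed hydroboration with pinacolborane (Et3N, CH2Cl2, rt) should give the isolable nucleophile 4,4,5,5-tetramethyl-2-[(1E,3E,5E)-4-methyl-6-[(1S)-2,6,6-trimethylcyclohex-2-en-1-yl]hexa-1,3,5-trien-1-yl]-1,3,2-dioxaborolane F1, which can be purified and dosed exactly. A twofold Suzuki–Miyaura coupling of F1 with 15 (Pd(PPh3)4, aqueous KOH, THF, rt, dark) then forms the same C12–C13 and C12'–C13' bonds and comes back to the route at 19.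

2. Step 11. Hydrozirconation may place zirconium next to the alkenyl group instead of on the methyl-bearing carbon, or excess hydride may add to the diene, giving regioisomeric or over-reduced iodides. Fallback: setting out from 12, anti addition of I2 (CH2Cl2, rt, dark) gives (E)-1,2-diiodoprop-1-ene F2. A twofold Stille coupling of commercial (E)-1,2-bis(tributylstannyl)ethene with an excess of F2 (PdCl2(MeCN)2, DMF, rt) should react at the less hindered CH–I terminus with retention and give the diiodide with its regiochemistry fixed by the starting materials; the route is rejoined at 15.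

3. Step 2. Fractional crystallisation may enrich one racemic diastereomer insufficiently (co-crystallisation), which would translate directly into loss of enantiomeric purity at C6 after the lipase step. Fallback: setting out from 1, the racemate is resolved directly by preparative supercritical-fluid chromatography on a polysaccharide-based chiral stationary phase, and the (S)-enantiomer is taken on at 6; steps 1–5 are then not needed and no new compound is made.

**Further compounds**
F1 | step 12 | 4,4,5,5-tetramethyl-2-[(1E,3E,5E)-4-methyl-6-[(1S)-2,6,6-trimethylcyclohex-2-en-1-yl]hexa-1,3,5-trien-1-yl]-1,3,2-dioxaborolane | CC1=CCCC(C)(C)[C@@H]1/C=C/C(C)=C/C=C/B1OC(C)(C)C(C)(C)O1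
F2 | step 11 | (E)-1,2-diiodoprop-1-ene | I/C=C(C)/I
F0 | step 2 | none | none
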